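**Strategy.** Acid-chain numbering is used (C1 = CO2H; ring oxygens O1 on C6, O2 on C3). The 1,2-dioxane is cut at C4–C5 and C6–O1. The ring CH2 (C5) and the quaternary peroxy carbon C6 with its methyl are read as a 2-methylallyl terminus, C3/C4 with the C4 methyl as propanal, and O1–O2 as dioxygen. One aerobic enamine-radical [2+2+2] peroxy-annulation of the complete triene with propanal and air therefore assembles the whole ring as a lactol and sets C4 by catalyst control. C3 is then relayed from C4/C6 by axial capture of the peroxycarbenium ion. The triene arises from an Evans alkylation, an organocatalytic vinylation and a Julia–Kocienski olefination.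

Key step: step 7

Remark: O2 capture at C6 in step 7 is assumed to be unselective, so the route relies on separating the two C6 epimers there. Lactol 16 and acetate 18 are carried as mixtures at C3, which becomes planar in step 9.

Step 1
Reactants: 1 (S)-4-benzyl-3-propanoyl-1,3-oxazolidin-2-one; 2 3-bromo-2-methylprop-1-ene
Product: 3 (S)-4-benzyl-3-[(2R)-2,4-dimethylpent-4-enoyl]-1,3-oxazolidin-2-one
Conditions: NaN(SiMe3)2, THF, −78 °C; then 2 (3 equiv), −78 → −45 °C
Reagents that add atoms: 3-bromo-2-methylprop-1-ene (C=C(C)CBr)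
Why: Evans alkylation: the chelated (Z)-sodium enolate is alkylated by the allylic bromide on the face away from the benzyl group, which sets the (R) centre that becomes C8.

Step 2
Reactants: 3 (S)-4-benzyl-3-[(2R)-2,4-dimethylpent-4-enoyl]-1,3-oxazolidin-2-one
Product: 4 (2R)-2,4-dimethylpent-4-en-1-ol
Conditions: LiBH4, MeOH (1.1 equiv), Et2O, 0 °C
Reagents that add atoms: none
Why: Reductive cleavage of the N-acyl oxazolidinone by borohydride should give the primary alcohol without touching the α-stereocentre or the alkene.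

Step 3
Reactants: 4 (2R)-2,4-dimethylpent-4-en-1-ol; 5 1-phenyl-1H-tetrazole-5-thiol
Product: 6 5-{[(2R)-2,4-dimethylpent-4-en-1-yl]sulfanyl}-1-phenyl-1H-tetrazole
Conditions: PPh3, DIAD, THF, 0 → 23 °C
Reagents that add atoms: 1-phenyl-1H-tetrazole-5-thiol (Sc1nnnn1-c1ccccc1)
Why: Mitsunobu thioetherification of an unhindered primary alcohol with an acidic heteroaryl thiol; the stereocentre is not involved.

Step 4
Reactants: 6 5-{[(2R)-2,4-dimethylpent-4-en-1-yl]sulfanyl}-1-phenyl-1H-tetrazole; 7 hydrogen peroxide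
Product: 8 5-{[(2R)-2,4-dimethylpent-4-en-1-yl]sulfonyl}-1-phenyl-1H-tetrazole
Conditions: (NH4)6Mo7O24·4H2O (10 mol %), 30% aq. H2O2, EtOH, 0 → 23 °C
Reagents that add atoms: hydrogen peroxide (OO)
Why: Molybdate-catalysed oxidation of the sulfide to the sulfone is much faster than epoxidation of an unactivated 1,1-disubstituted alkene.

Step 5
Reactants: 9 (E)-but-2-enal; 10 potassium trifluoro[(E)-2-phenylethenyl]borate
Product: 11 (3S,4E)-3-methyl-5-phenylpent-4-enal
Conditions: (2R,5R)-5-benzyl-2-tert-butyl-3-methylimidazolidin-4-one·HCl (20 mol %), HF (1 equiv), DME, −20 °C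
Reagents that add atoms: potassium trifluoro[(E)-2-phenylethenyl]borate ([K+].F[B-](F)(F)/C=C/c1ccccc1), water (O)
Why: Iminium-catalysed conjugate vinylation of an enal with a vinyl trifluoroborate: the benzyl group of the catalyst shields one face of the iminium β-carbon, and the (2R,5R) enantiomer is chosen by the established facial model to give the (S) centre that becomes C12.

Step 6
Reactants: 8 5-{[(2R)-2,4-dimethylpent-4-en-1-yl]sulfonyl}-1-phenyl-1H-tetrazole; 11 (3S,4E)-3-methyl-5-phenylpent-4-enal
Product: 12 [(1E,3S,5E,7R)-3,7,9-trimethyldeca-1,5,9-trien-1-yl]benzene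
Conditions: KN(SiMe3)2, DME, −60 °C; then 11, −60 → 23 °C
Reagents that add atoms: (3S,4E)-3-methyl-5-phenylpent-4-enal (O=CC[C@H](C)/C=C/c1ccccc1)
Why: Julia–Kocienski olefination: the potassium sulfonyl carbanion in DME adds to the aldehyde and, after Smiles rearrangement and loss of SO2, should give the (E)-C9=C10 alkene without touching either stereocentre.

Step 7
Reactants: 12 [(1E,3S,5E,7R)-3,7,9-trimethyldeca-1,5,9-trien-1-yl]benzene; 13 propanal; 14 dioxygen
Product: 16 (4S,6S)-4,6-dimethyl-6-[(2R,3E,6S,7E)-2,6-dimethyl-8-phenylocta-3,7-dien-1-yl]-1,2-dioxan-3-ol, via γ-hydroperoxy aldehyde 15 (not isolated)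
Conditions: 13 (5 equiv), (2R,5R)-5-benzyl-2-tert-butyl-3-methylimidazolidin-4-one·CF3CO2H (30 mol %), Fe(phen)3(PF6)3 (15 mol %; phen = 1,10-phenanthroline), air (1 atm), H2O (3 equiv), DME, −20 °C; chromatographic separation of the C6 epimers
Reagents that add atoms: propanal (CCC=O), dioxygen (O=O), water (O)
Why: Proposed new method: the imidazolidinone condenses with 13 to the (E)-enamine, trivalent iron oxidises it to the 3π-electron radical cation, C4 of this electrophilic radical adds to the unhindered CH2 terminus (C5) of the 1,1-disubstituted alkene of 12, the tertiary C6 radical captures O2 (C6–O1), and divalent iron reduces the peroxyl radical (regenerating trivalent iron) to hydroperoxide 15, held as its iminium ion. The closest known reaction types are the organo-SOMO carbo-oxidation of alkenes with aldehyde-derived enamine radical cations and the aerobic peroxycyclisation of 1,1-disubstituted alkenes with 1,3-dicarbonyl compounds catalysed by Mn(OAc)3, which forms 1,2-dioxan-3-ols through the same sequence of radical addition, O2 capture and hemiacetal closure. The 1,2-dioxane ring closes by 6-exo-trig attack of the hydroperoxide oxygen on the iminium (aldehyde) carbon C3, and hydrolysis releases lactol 16 and the catalyst. C4 is set by the catalyst: by the shielding model of this imidazolidinone the benzyl group of the (2R,5R) enantiomer blocks the Si face of the enamine, so C5 bonds to the Re face (4S); C6 is formed without facial control, both C6 epimers are expected in similar amounts and the (6S) lactol is to be separated by chromatography; the hemiacetal carbon C3 is left as a mixture that step 9 erases. The step needs site selectivity among three alkenes and C–C bond formation ahead of oxygen capture: only the terminal CH2 is unhindered and leads to a tertiary radical, whereas each 1,2-disubstituted alkene would have to be attacked next to a branched carbon, and an excess of 13 under air at −20 °C is meant to absorb direct oxygenation of the enamine radical cation and to slow cyclisation of the peroxyl radical onto C9.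

Step 8
Reactants: 16 (4S,6S)-4,6-dimethyl-6-[(2R,3E,6S,7E)-2,6-dimethyl-8-phenylocta-3,7-dien-1-yl]-1,2-dioxan-3-ol; 17 acetic anhydride
Product: 18 (4S,6S)-4,6-dimethyl-6-[(2R,3E,6S,7E)-2,6-dimethyl-8-phenylocta-3,7-dien-1-yl]-1,2-dioxan-3-yl acetate
Conditions: Ac2O, pyridine, DMAP (5 mol %), CH2Cl2, 0 °C
Reagents that add atoms: acetic anhydride (CC(=O)OC(C)=O)
Why: Acylation of the hemiacetal hydroxyl of the cyclic peroxy-lactol should lock the ring form, protect C4 from epimerisation through the open aldehyde, and install the leaving group for step 9.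

Step 9
Reactants: 18 (4S,6S)-4,6-dimethyl-6-[(2R,3E,6S,7E)-2,6-dimethyl-8-phenylocta-3,7-dien-1-yl]-1,2-dioxan-3-yl acetate; 19 1,1-bis(trimethylsilyloxy)ethene
Product: 21 2-[(3S,4S,6S)-4,6-dimethyl-6-[(2R,3E,6S,7E)-2,6-dimethyl-8-phenylocta-3,7-dien-1-yl]-1,2-dioxan-3-yl]acetic acid, via trimethylsilyl ester 20 (not isolated)
Conditions: 19 (3 equiv), Me3SiOSO2CF3 (0.3 equiv), CH2Cl2, −78 °C; then aqueous citric acid, 0 °C
Reagents that add atoms: 1,1-bis(trimethylsilyloxy)ethene (C=C(O[Si](C)(C)C)O[Si](C)(C)C)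
Why: Mukaiyama-type substitution through the 1,2-dioxan-3-ylium (peroxycarbenium) ion, known for 3-acyloxy and 3-alkoxy cyclic peroxides: the half-chair is locked with the C4 and C6 methyl groups equatorial (the flipped form would place them 1,3-diaxial), so the ketene acetal should add along the axial trajectory at C3, cis to the C4 methyl (3S), and hydrolysis of silyl ester 20 on work-up gives the acid.

**Compound list**

1 | (S)-4-benzyl-3-propanoyl-1,3-oxazolidin-2-one | CCC(=O)N1[C@@H](Cc2ccccc2)COC1=O | starting material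
2 | 3-bromo-2-methylprop-1-ene | C=C(C)CBr | starting material
3 | (S)-4-benzyl-3-[(2R)-2,4-dimethylpent-4-enoyl]-1,3-oxazolidin-2-one | C=C(C)C[C@@H](C)C(=O)N1[C@@H](Cc2ccccc2)COC1=O | intermediate
4 | (2R)-2,4-dimethylpent-4-en-1-ol | C=C(C)C[C@@H](C)CO | intermediate
5 | 1-phenyl-1H-tetrazole-5-thiol | Sc1nnnn1-c1ccccc1 | starting material
6 | 5-{[(2R)-2,4-dimethylpent-4-en-1-yl]sulfanyl}-1-phenyl-1H-tetrazole | C=C(C)C[C@@H](C)CSc1nnnn1-c1ccccc1 | intermediate
7 | hydrogen peroxide | OO | starting material
8 | 5-{[(2R)-2,4-dimethylpent-4-en-1-yl]sulfonyl}-1-phenyl-1H-tetrazole | C=C(C)C[C@@H](C)CS(=O)(=O)c1nnnn1-c1ccccc1 | intermediate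
9 | (E)-but-2-enal | C/C=C/C=O | starting material
10 | potassium trifluoro[(E)-2-phenylethenyl]borate | [K+].F[B-](F)(F)/C=C/c1ccccc1 | starting material
11 | (3S,4E)-3-methyl-5-phenylpent-4-enal | O=CC[C@H](C)/C=C/c1ccccc1 | intermediate
12 | [(1E,3S,5E,7R)-3,7,9-trimethyldeca-1,5,9-trien-1-yl]benzene | C=C(C)C[C@@H](C)/C=C/C[C@H](C)/C=C/c1ccccc1 | intermediate
13 | propanal | CCC=O | starting material
14 | dioxygen | O=O | starting material
15 | (2S,4S,6R,7E,10S,11E)-4-hydroperoxy-2,4,6,10-tetramethyl-12-phenyldodeca-7,11-dienal (ring-open tautomer, formed as its iminium ion) | C[C@H](/C=C/c1ccccc1)C/C=C/[C@H](C)C[C@](C)(OO)C[C@H](C)C=O | intermediate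
16 | (4S,6S)-4,6-dimethyl-6-[(2R,3E,6S,7E)-2,6-dimethyl-8-phenylocta-3,7-dien-1-yl]-1,2-dioxan-3-ol (both C3 anomers) | C[C@H](/C=C/c1ccccc1)C/C=C/[C@H](C)C[C@@]1(C)C[C@H](C)C(O)OO1 | intermediate
17 | acetic anhydride | CC(=O)OC(C)=O | starting material
18 | (4S,6S)-4,6-dimethyl-6-[(2R,3E,6S,7E)-2,6-dimethyl-8-phenylocta-3,7-dien-1-yl]-1,2-dioxan-3-yl acetate (both C3 anomers) | C[C@H](/C=C/c1ccccc1)C/C=C/[C@H](C)C[C@@]1(C)C[C@H](C)C(OC(C)=O)OO1 | intermediate
19 | 1,1-bis(trimethylsilyloxy)ethene | C=C(O[Si](C)(C)C)O[Si](C)(C)C | starting material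
20 | trimethylsilyl 2-[(3S,4S,6S)-4,6-dimethyl-6-[(2R,3E,6S,7E)-2,6-dimethyl-8-phenylocta-3,7-dien-1-yl]-1,2-dioxan-3-yl]acetate | C[C@H](/C=C/c1ccccc1)C/C=C/[C@H](C)C[C@@]1(C)C[C@H](C)[C@H](CC(=O)O[Si](C)(C)C)OO1 | intermediate
21 | 2-[(3S,4S,6S)-4,6-dimethyl-6-[(2R,3E,6S,7E)-2,6-dimethyl-8-phenylocta-3,7-dien-1-yl]-1,2-dioxan-3-yl]acetic acid | C[C@H](/C=C/c1ccccc1)C/C=C/[C@H](C)C[C@@]1(C)C[C@H](C)[C@H](CC(=O)O)OO1 | target

**Step count.** Total: 9 steps. Longest linear sequence: 8 steps (1, 2, 3, 4, 6, 7, 8, 9); step 5 is convergent.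

**Steps most likely to fail**

Step 7 (proposed new method). What may go wrong is capture of O2 by the enamine radical cation before it reaches the alkene, chain autoxidation of propanal, and the absence of facial control when the C6 radical takes up O2. The fallback uses known chemistry, sets out from 12 and comes back at 16. It is the aerobic peroxycyclisation of alkenes with 1,3-dicarbonyl compounds under Mn(OAc)3·2H2O (catalytic) and Mn(OAc)2 in AcOH under air at 23 °C. Run with tert-butyl 2-methyl-3-oxopropanoate, it should form the same C4–C5/C6–O1 bond pair from a manganese enolate radical and give tert-butyl (6S)-3-hydroxy-4,6-dimethyl-6-[(2R,3E,6S,7E)-2,6-dimethyl-8-phenylocta-3,7-dien-1-yl]-1,2-dioxane-4-carboxylate F1. CF3CO2H in CH2Cl2 at 0 °C would cleave the ester to (6S)-3-hydroxy-4,6-dimethyl-6-[(2R,3E,6S,7E)-2,6-dimethyl-8-phenylocta-3,7-dien-1-yl]-1,2-dioxane-4-carboxylic acid F2. Its ring-open β-formyl acid tautomer should lose CO2 on warming to 40 °C and return 16. In this fallback C4 is not catalyst-controlled, so both C4 and C6 would have to be secured by separation.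

Step 9. What may go wrong is ionisation of the tertiary C6–O1 bond or fragmentation of the peroxycarbenium ion before C–C bond formation, and erosion of the axial selectivity.

Step 6. What may go wrong is incomplete E selectivity with the β-branched sulfone anion and enolisation of the α-unbranched aldehyde by the base. The fallback sets out from 4 and 11, comes back at 12, and reverses the roles of the two fragments so that an unbranched sulfone meets an α-branched aldehyde. Dess–Martin periodinane in CH2Cl2 oxidises 4 to (2R)-2,4-dimethylpent-4-enal F3. NaBH4 in MeOH reduces 11 to (3S,4E)-3-methyl-5-phenylpent-4-en-1-ol F4. Mitsunobu reaction with 5 (PPh3, DIAD, THF) gives 5-{[(3S,4E)-3-methyl-5-phenylpent-4-en-1-yl]sulfanyl}-1-phenyl-1H-tetrazole F5. (NH4)6Mo7O24·4H2O and H2O2 in EtOH give 5-{[(3S,4E)-3-methyl-5-phenylpent-4-en-1-yl]sulfonyl}-1-phenyl-1H-tetrazole F6. Julia–Kocienski olefination of F6 with F3 (KN(SiMe3)2, DME, −60 °C) then gives 12.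

Further compounds
F1 | step 7 | tert-butyl (6S)-3-hydroxy-4,6-dimethyl-6-[(2R,3E,6S,7E)-2,6-dimethyl-8-phenylocta-3,7-dien-1-yl]-1,2-dioxane-4-carboxylate | C[C@H](/C=C/c1ccccc1)C/C=C/[C@H](C)C[C@@]1(C)CC(C)(C(=O)OC(C)(C)C)C(O)OO1
F2 | step 7 | (6S)-3-hydroxy-4,6-dimethyl-6-[(2R,3E,6S,7E)-2,6-dimethyl-8-phenylocta-3,7-dien-1-yl]-1,2-dioxane-4-carboxylic acid | C[C@H](/C=C/c1ccccc1)C/C=C/[C@H](C)C[C@@]1(C)CC(C)(C(O)=O)C(O)OO1
F3 | step 6 | (2R)-2,4-dimethylpent-4-enal | C=C(C)C[C@@H](C)C=O
F4 | step 6 | (3S,4E)-3-methyl-5-phenylpent-4-en-1-ol | OCC[C@H](C)/C=C/c1ccccc1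
F5 | step 6 | 5-{[(3S,4E)-3-methyl-5-phenylpent-4-en-1-yl]sulfanyl}-1-phenyl-1H-tetrazole | c1ccccc1-n1nnnc1SCC[C@H](C)/C=C/c1ccccc1
F6 | step 6 | 5-{[(3S,4E)-3-methyl-5-phenylpent-4-en-1-yl]sulfonyl}-1-phenyl-1H-tetrazole | c1ccccc1-n1nnnc1S(=O)(=O)CC[C@H](C)/C=C/c1ccccc1
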